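Numbering: ring C1 (CH2OAc), C2 (=CH), C3 (C=O), C4 (epoxide C carrying the chain), C5 (epoxide CH), C6 (C=O); chain C1′ (CHOAc) to C6′ (CHO).
Enabling feature: C1′ is an acetoxy-bearing allylic carbon held between the quaternary epoxide carbon C4 of the six-membered ring and the (E)-trisubstituted C2′=C3′(CH3) bond, the retron of syn-methylmetalation of a terminal alkyne followed by addition of the alkenylmetal to a C4 formyl group.
Cuts: C6′=O (to the allylic alcohol) and C6=O (to a ketal); then C1′–C2′, C3′–CH3 and the C1′ O–acetyl bond in one operation; then the C4–O/C5–O epoxide bonds. The carbocycle is never built: it is the ring of 2,5-dimethoxyterephthalaldehyde after oxidative dearomatisation.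
Forward: the two formyl groups are told apart (demethylation, phenoxide-controlled reduction, enzymatic acetylation, second reduction), the phenol is oxidised to the quinone monoketal, the ketal is exchanged for a C2-symmetric dioxane, C4=C5 is epoxidised, C1′ is raised to the aldehyde, the chain is joined, ketal and silyl ether are removed, and C6′ is oxidised last.
Stereochemistry: C4/C5 from auxiliary-directed nucleophilic epoxidation (cis-fused by necessity), C1′ by 1,2-induction from C4 in the aldehyde addition, C2′=C3′ from syn-carbometalation, C4′=C5′ from the (E)-enynol.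
The ketal sits on C6 and the ketone on C3 so that the peroxide attacks the unsubstituted C5; C6 stays masked through the key step so that no ene-dione meets the organometallic.

Key step: step 10

Assumption: (2R,4R)-pentane-2,4-diol is taken as the antipode whose spiroketal opens the face of C4=C5 that leads to the (4R,5S)-epoxide; if the auxiliary induces the opposite sense, the (2S,4S)-diol is used and nothing else changes.

Step 1
Reactants: 1 2,5-dimethoxyterephthalaldehyde
Product: 2 2-hydroxy-5-methoxyterephthalaldehyde
Conditions: BCl3 (1.1 equiv), CH2Cl2, −78 → 0 °C; H2O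
Reagents that add atoms: none
Why: Boron trichloride binds a formyl oxygen and cleaves only the methyl ether held in the resulting six-membered chelate (chelation-assisted ortho-demethylation), and with one equivalent the dichloroboryl phenoxide formed in the first cleavage uses up the reagent, so the second methoxy group should survive.

Step 2
Reactants: 2 2-hydroxy-5-methoxyterephthalaldehyde
Product: 3 2-hydroxy-4-(hydroxymethyl)-5-methoxybenzaldehyde
Conditions: NaOH (1.0 equiv), NaBH4 (0.3 equiv), EtOH–H2O, 0 °C; aq NH4Cl
Reagents that add atoms: none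
Why: In the phenoxide the formyl group ortho to O⁻ is a vinylogous carboxylate and resists borohydride, so the limited hydride should go to the formyl group that is meta to O⁻ and ortho to OCH3 (chemoselective NaBH4 reduction).

Step 3
Reactants: 3 2-hydroxy-4-(hydroxymethyl)-5-methoxybenzaldehyde
Product: 4 (4-formyl-5-hydroxy-2-methoxyphenyl)methyl acetate
Conditions: immobilised Candida antarctica lipase B, vinyl acetate (3 equiv), THF, 30 °C
Reagents that add atoms: vinyl acetate, CC(=O)OC=C
Why: Lipase-catalysed transesterification with an enol ester acylates primary aliphatic alcohols and leaves phenols (here also hydrogen-bonded to the formyl group) untouched, and tautomerisation of the released vinyl alcohol makes the acyl transfer irreversible.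

Step 4
Reactants: 4 (4-formyl-5-hydroxy-2-methoxyphenyl)methyl acetate
Product: 5 [5-hydroxy-4-(hydroxymethyl)-2-methoxyphenyl]methyl acetate
Conditions: NaBH4 (1.0 equiv), THF–MeOH (4:1), 0 °C; aq NH4Cl
Reagents that add atoms: none
Why: Excess borohydride in a protic medium reduces the remaining salicyl-type aldehyde at 0 °C, a temperature at which a primary acetate is not attacked, so the two benzylic carbons end up differentiated as CH2OH (ortho to OH) and CH2OAc (ortho to OCH3).

Step 5
Reactants: 5 [5-hydroxy-4-(hydroxymethyl)-2-methoxyphenyl]methyl acetate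
Product: 6 [4-(hydroxymethyl)-6,6-dimethoxy-3-oxocyclohexa-1,4-dien-1-yl]methyl acetate
Conditions: PhI(OAc)2 (1.05 equiv), MeOH, 0 °C; NaHCO3
Reagents that add atoms: methanol, CO
Why: Two-electron oxidation of the para-methoxyphenol by iodine(III) and capture of the phenoxenium ion by methanol at the methoxy-bearing carbon (oxidative dearomatisation to a quinone monoketal) places the ketone at C3 next to the hydroxymethyl-bearing C4 and the ketal at C6.

Step 6
Reactants: 6 [4-(hydroxymethyl)-6,6-dimethoxy-3-oxocyclohexa-1,4-dien-1-yl]methyl acetate; 7 (2R,4R)-pentane-2,4-diol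
Product: 8 [(2R,4R)-10-(hydroxymethyl)-2,4-dimethyl-9-oxo-1,5-dioxaspiro[5.5]undeca-7,10-dien-7-yl]methyl acetate (6 with the C6 ketal exchanged for the (4R,6R)-4,6-dimethyl-1,3-dioxane)
Conditions: 7 (3 equiv), PPTS (10 mol %), benzene, 70 °C, 4 Å MS
Reagents that add atoms: none
Why: Acid-catalysed transketalisation through the 4-oxocyclohexadienyl oxocarbenium ion is driven to the spiro-1,3-dioxane by removal of methanol and by ring formation, and it places a C2-symmetric auxiliary directly beside C5 without creating a new stereocentre.

Step 7
Reactants: 8 spiroketal dienone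
Product: 9 (4R,5S)-4,5-epoxide of 8 (oxirane across C4–C5, CH2OH on C4, C3 ketone and C1=C2 retained)
Conditions: Ph3COOH (1.5 equiv), KHMDS (1.3 equiv), THF, −78 °C, premixed; then 8, −78 → −35 °C; aq NH4Cl
Reagents that add atoms: trityl hydroperoxide, OOC(c1ccccc1)(c1ccccc1)c1ccccc1
Why: In this Weitz–Scheffer nucleophilic epoxidation the bulky potassium peroxide should add to C5, the only unsubstituted β-carbon of the dienone (C1 carries CH2OAc), on the face left open by the dioxane methyl groups, and the C3 enolate then closes on O–O with loss of trityloxide, which fixes C4 and C5 together as a cis-fused epoxide whose minor diastereomer, if any, is removed by chromatography.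

Step 8
Reactants: 9 (4R,5S)-epoxy alcohol
Product: 10 (4S,5S)-4-formyl-4,5-epoxide (CHO in place of CH2OH; same spatial arrangement as 9, the C4 descriptor changes by CIP rank only)
Conditions: Dess–Martin periodinane (1.3 equiv), NaHCO3, CH2Cl2, 0 °C → rt; used without chromatography
Reagents that add atoms: none
Why: Dess–Martin oxidation of the primary epoxy alcohol stops at the aldehyde, which has no α-hydrogen and so can neither epimerise nor enolise, while bicarbonate buffers the acetic acid released.

Step 9
Reactants: 11 (2E)-pent-2-en-4-yn-1-ol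
Product: 12 tert-butyldimethyl{[(2E)-pent-2-en-4-yn-1-yl]oxy}silane
Conditions: TBSCl, imidazole, CH2Cl2, 0 °C → rt
Reagents that add atoms: tert-butyldimethylsilyl chloride, CC(C)(C)[Si](C)(C)Cl
Why: Imidazole-mediated silylation of a primary allylic alcohol gives an ether that is inert to Me3Al, MeLi and the alanate, so the future aldehyde terminus travels as a neutral group.

Step 10
Reactants: 10 (4S,5S)-4-formyl-4,5-epoxide; 12 silyl enyne; 13 trimethylaluminium
Product: 17 (4R,5S,1′S) coupled C1′ acetate bearing the C6′ TBS ether and the C6 spiroketal, via dienyldimethylalane 14 (not isolated), via lithium dienyltrimethylalanate 15 (not isolated), via aluminate alkoxide 16 (not isolated)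
Conditions: 12 (1.6 equiv), Me3Al (3.2 equiv), Cp2ZrCl2 (0.25 equiv), CH2Cl2, 0 °C → rt; volatiles (excess Me3Al) removed in vacuo; THF–hexane, MeLi (1.0 equiv per alane), −78 °C; 10 (1.0 equiv), THF, −78 °C; Ac2O (5 equiv), DMAP (0.2 equiv), −78 → 0 °C; aq Rochelle salt
Reagents that add atoms: acetic anhydride, CC(=O)OC(C)=O
Why: Cp2ZrCl2 and Me3Al generate a methylzirconocene–chloroaluminate pair that adds CH3 and metal syn across the terminal alkyne of 12 (CH3 to the internal C3′, metal to C2′), and Zr-to-Al exchange releases (1E,3E)-dienylalane 14 and returns the catalyst. MeLi turns 14 into the nucleophilic ate complex 15, which transfers its sp2 carbon with retention to the formyl carbon of 10, and the resulting aluminate alkoxide 16 is acetylated in the same flask by Ac2O/DMAP, so a free C1′ alkoxide never lingers beside the epoxide (no Payne-type shift). The closest known reaction types are the Negishi zirconium-catalysed carboalumination of conjugated enynes and the 1,2-addition of lithium alkenylalanates to aldehydes; no ring closes, and the bonds made are C3′–CH3, C1′–C2′ and O–acetyl. The one new stereocentre, C1′, is controlled by the adjacent quaternary C4: with the formyl C=O antiperiplanar to the C4–O epoxide bond (Cornforth arrangement; the polar Felkin–Anh picture with attack anti to C4–O leads to the same result) the alkenyl group should pass the bent-back C5–H flank and not the flank lined by the C3 carbonyl oxygen, which gives (1′S). The C2′=C3′ geometry is E because syn addition leaves aluminium trans to C4′, and C4′=C5′ is carried over unchanged from 11. The step needs chemoselectivity for CHO over the C3 enone, the acetate ester and the epoxide, which is secured because the formyl group is the most electrophilic and least hindered carbonyl, the C3 ketone is conjugated and flanked by quaternary C4, C6 is masked as the ketal so that no ene-dione acceptor is present, and the addition is run at −78 °C in THF, where solvated Li⁺ is unlikely to bridge the C1′ and C3 carbonyl oxygens.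

Step 11
Reactants: 17 (4R,5S,1′S) coupled C1′ acetate
Product: 18 (4R,5S,1′S)-epoxyquinone dienol (C3 and C6 ketones, C1 CH2OAc, chain (1S,2E,4E)-1-acetoxy-6-hydroxy-3-methylhexa-2,4-dienyl on C4)
Conditions: 48% aq HF–MeCN (1:9), 0 °C → rt
Reagents that add atoms: water, O
Why: Aqueous HF in acetonitrile cleaves the primary silyl ether and hydrolyses the spiroketal through its oxocarbenium ion (acidic global unmasking), while the epoxide, flanked on both sides by carbonyl-level carbons, is deactivated toward acid opening and both acetates are stable at this acidity.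

Step 12
Reactants: 18 (4R,5S,1′S)-epoxyquinone dienol
Product: 19 target CNP0307549.1, (4R,5S)-1-(acetoxymethyl)-4-[(1S,2E,4E)-1-acetoxy-3-methyl-6-oxohexa-2,4-dienyl]-4,5-epoxycyclohex-1-ene-3,6-dione
Conditions: activated MnO2 (20 equiv), CH2Cl2, rt
Reagents that add atoms: none
Why: Activated MnO2 oxidises only the allylic (dienylic) primary alcohol, at neutral pH and without touching the epoxide, the acetates or the ene-dione, and the E,E geometry is retained.

Compound list
1 | 2,5-dimethoxyterephthalaldehyde | COc1cc(C=O)c(OC)cc1C=O | starting material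
2 | 2-hydroxy-5-methoxyterephthalaldehyde | COc1cc(C=O)c(O)cc1C=O | intermediate
3 | 2-hydroxy-4-(hydroxymethyl)-5-methoxybenzaldehyde | COc1cc(C=O)c(O)cc1CO | intermediate
4 | (4-formyl-5-hydroxy-2-methoxyphenyl)methyl acetate | COc1cc(C=O)c(O)cc1COC(C)=O | intermediate
5 | [5-hydroxy-4-(hydroxymethyl)-2-methoxyphenyl]methyl acetate | COc1cc(CO)c(O)cc1COC(C)=O | intermediate
6 | [4-(hydroxymethyl)-6,6-dimethoxy-3-oxocyclohexa-1,4-dien-1-yl]methyl acetate (quinone monoketal: C3 ketone, C6 dimethyl ketal) | CC(=O)OCC1=CC(=O)C(CO)=CC1(OC)OC | intermediate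
7 | (2R,4R)-pentane-2,4-diol | C[C@@H](O)C[C@@H](C)O | starting material
8 | [(2R,4R)-10-(hydroxymethyl)-2,4-dimethyl-9-oxo-1,5-dioxaspiro[5.5]undeca-7,10-dien-7-yl]methyl acetate (C6 spiroketal dienone) | CC(=O)OCC1=CC(=O)C(CO)=CC12O[C@H](C)C[C@@H](C)O2 | intermediate
9 | (4R,5S)-4,5-epoxide of 8, CH2OH on C4 | CC(=O)OCC1=CC(=O)[C@]2(CO)O[C@@H]2C13O[C@H](C)C[C@@H](C)O3 | intermediate
10 | (4S,5S)-4-formyl-4,5-epoxy enone spiroketal (aldehyde from 9) | CC(=O)OCC1=CC(=O)[C@]2(C=O)O[C@@H]2C13O[C@H](C)C[C@@H](C)O3 | intermediate
11 | (2E)-pent-2-en-4-yn-1-ol | C#C/C=C/CO | starting material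
12 | tert-butyldimethyl{[(2E)-pent-2-en-4-yn-1-yl]oxy}silane | C#C/C=C/CO[Si](C)(C)C(C)(C)C | intermediate
13 | trimethylaluminium | C[Al](C)C | starting material
14 | {(1E,3E)-5-[(tert-butyldimethylsilyl)oxy]-2-methylpenta-1,3-dien-1-yl}dimethylalane | C[Al](C)/C=C(C)/C=C/CO[Si](C)(C)C(C)(C)C | intermediate
15 | lithium {(1E,3E)-5-[(tert-butyldimethylsilyl)oxy]-2-methylpenta-1,3-dien-1-yl}trimethylalanate | [Li+].C[Al-](C)(C)/C=C(C)/C=C/CO[Si](C)(C)C(C)(C)C | intermediate
16 | lithium trimethylaluminate of the (1′S) C1′ alkoxide (adduct of 15 and 10) | [Li+].CC(=O)OCC1=CC(=O)[C@]2([C@H](/C=C(C)/C=C/CO[Si](C)(C)C(C)(C)C)O[Al-](C)(C)C)O[C@@H]2C13O[C@H](C)C[C@@H](C)O3 | intermediate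
17 | (4R,5S,1′S) coupled acetate: chain (1S,2E,4E)-1-acetoxy-6-[(tert-butyldimethylsilyl)oxy]-3-methylhexa-2,4-dienyl on C4, C3 ketone, C6 spiroketal, C1 CH2OAc | CC(=O)OCC1=CC(=O)[C@]2([C@H](/C=C(C)/C=C/CO[Si](C)(C)C(C)(C)C)OC(C)=O)O[C@@H]2C13O[C@H](C)C[C@@H](C)O3 | intermediate
18 | (4R,5S,1′S)-epoxyquinone dienol: chain (1S,2E,4E)-1-acetoxy-6-hydroxy-3-methylhexa-2,4-dienyl on C4 | CC(=O)OCC1=CC(=O)[C@]2([C@H](/C=C(C)/C=C/CO)OC(C)=O)O[C@@H]2C1=O | intermediate
19 | CNP0307549.1, (4R,5S)-1-(acetoxymethyl)-4-[(1S,2E,4E)-1-acetoxy-3-methyl-6-oxohexa-2,4-dienyl]-4,5-epoxycyclohex-1-ene-3,6-dione | CC(=O)OCC1=CC(=O)[C@]2([C@H](/C=C(C)/C=C/C=O)OC(C)=O)O[C@@H]2C1=O | target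

Total steps: 12. Longest linear sequence: 11 steps (1 to 19 through steps 1–8, 10, 11 and 12); step 9 is the one-step side branch.

Steps most likely to fail

Step 10. Lithium may bridge the C1′ and C3 carbonyl oxygens and turn the alkenyl group toward the face next to the epoxide oxygen (poor or reversed facial selectivity), or alkenyl or methyl transfer to the C3 ketone may compete. The fallback sets out from aldehyde 10 and alane 14 and returns at 17. Iodinolysis of 14 (I2, THF, −30 °C) should give dienyl iodide F1. A catalytic asymmetric Nozaki–Hiyama–Kishi coupling of F1 with 10 (CrCl2 and NiCl2 catalytic, chiral sulfonamide–oxazoline ligand, Mn, Cp2ZrCl2, MeCN) is aldehyde-selective in the presence of ketones and esters and sets C1′ under ligand control; it should give allylic alcohol F2. Ac2O, pyridine and DMAP then give 17.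

Step 7. The peroxide may add slowly, or stray to C1 or to the acetate carbonyl, because C4=C5 is only singly activated and α-branched; weak face discrimination would cost material even though the diastereomers stay separable. The fallback sets out from 8 and returns at 10. The oxidation is done first: Dess–Martin periodinane converts 8 into formyl dienone F3, in which C5 is β to two carbonyl groups. Potassium trityl peroxide at −78 °C should then epoxidise this alkylidene-1,3-dicarbonyl bond quickly and at C5 only, under the same auxiliary control, and deliver 10 directly.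

Step 11. Hydrolysis of the hindered, electronically deactivated dioxane ketal may lag behind acid-promoted damage (acetyl migration, ionisation or transposition of the dienol, epoxide opening). The fallback sets out from 17 and returns at 19. HF·pyridine buffered with pyridine in THF removes only the silyl group and should give dienol ketal F4; MnO2 gives dienal ketal F5. The auxiliary is then taken off last, from the acid-tolerant dienal, by acid-catalysed exchange into acetone (TsOH, acetone, rt), which gives 19.

Further compounds
F1 | step 10 | tert-butyl{[(2E,4E)-5-iodo-4-methylpenta-2,4-dien-1-yl]oxy}dimethylsilane | I/C=C(C)/C=C/CO[Si](C)(C)C(C)(C)C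
F2 | step 10 | (4R,5S,1′S) C1′ alcohol corresponding to 17 (OH in place of the C1′ acetate) | CC(=O)OCC1=CC(=O)[C@]2([C@H](/C=C(C)/C=C/CO[Si](C)(C)C(C)(C)C)O)O[C@@H]2C13O[C@H](C)C[C@@H](C)O3
F3 | step 7 | [(2R,4R)-10-formyl-2,4-dimethyl-9-oxo-1,5-dioxaspiro[5.5]undeca-7,10-dien-7-yl]methyl acetate (4-formyl dienone spiroketal) | CC(=O)OCC1=CC(=O)C(C=O)=CC12O[C@H](C)C[C@@H](C)O2
F4 | step 11 | (4R,5S,1′S) dienol ketal (17 without the silyl group) | CC(=O)OCC1=CC(=O)[C@]2([C@H](/C=C(C)/C=C/CO)OC(C)=O)O[C@@H]2C13O[C@H](C)C[C@@H](C)O3
F5 | step 11 | (4R,5S,1′S) dienal ketal (target with C6 still as the spiroketal) | CC(=O)OCC1=CC(=O)[C@]2([C@H](/C=C(C)/C=C/C=O)OC(C)=O)O[C@@H]2C13O[C@H](C)C[C@@H](C)O3
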